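The benzene of the target (ring A) carries three oxygens (O5, O7, O8a) interleaved with three carbons (C4a, C6, C8), and the pyranone may be built only on O8a and C4a. The route rests on a Danheiser benzannulation. A thermal cascade between a 4-prenyl-3-ethoxycyclobutenone and a siloxyalkyne that already holds the (R)-configured C8 side chain creates C7–C8 and C4a–C8a, then closes ring A. It leaves O7 free, O8a silylated, O5 ethylated and C4a–H as the single open position. The side-chain carboxyl travels as a silyl ester through the ynolate chemistry. Formylation at C4a, alkyne hydroacylation and an alkaloid-controlled oxa-Michael closure complete the cis-dimethylpyranone.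

Key step: step 6

Remark: quinine is assumed to impose the 2R sense here as it does on related o-tigloylphenols; if the sense proves opposite, quinidine takes its place.

Step 1
Reactants: 1 5-methylhex-4-enoic acid; 2 ethoxyacetylene
Product: 5 3-ethoxy-4-(3-methylbut-2-en-1-yl)cyclobut-2-en-1-one (racemic), via 5-methylhex-4-enoyl chloride 3 (not isolated), via prenylketene 4 (not isolated)
Conditions: (COCl)2, cat. DMF, CH2Cl2, 0 °C → rt, concentrate; then 2 (1.5 equiv), Et3N, Et2O, 0 °C → rt, slow addition of 3
Reagents that add atoms: none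
Why: Dehydrochlorination of the acid chloride gives the aldoketene, whose carbonyl carbon is attacked by the nucleophilic terminal carbon of the ynol ether in a regioselective ketene–alkyne [2+2] cycloaddition, the standard entry to 3-alkoxycyclobutenones; C4 forms racemic and is erased in step 6.

Step 2
Reactants: 6 (4R)-4-propyldihydrofuran-2(3H)-one
Product: 8 methyl (3R)-3-(hydroxymethyl)hexanoate, via sodium (3R)-3-(hydroxymethyl)hexanoate 7 (not isolated)
Conditions: NaOH (1.05 equiv), MeOH–H2O, rt; evaporate; MeI, DMF, rt; used at once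
Reagents that add atoms: sodium hydroxide [Na+].[OH-]; iodomethane CI
Why: Lactone saponification followed by SN2 O-methylation of the carboxylate salt gives the open hydroxy ester under neutral conditions, avoiding the acid that drives relactonization and leaving the stereocentre untouched.

Step 3
Reactants: 8 methyl (3R)-3-(hydroxymethyl)hexanoate
Product: 9 methyl (3R)-3-formylhexanoate
Conditions: Dess–Martin periodinane, NaHCO3, CH2Cl2, 0 °C → rt
Reagents that add atoms: none
Why: Buffered Dess–Martin oxidation takes the primary alcohol to the aldehyde under mild, non-basic conditions that should not epimerize the α-branched centre.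

Step 4
Reactants: 9 methyl (3R)-3-formylhexanoate
Product: 11 (3R)-3-ethynylhexanoic acid, via methyl (3R)-3-ethynylhexanoate 10 (not isolated)
Conditions: dimethyl (1-diazo-2-oxopropyl)phosphonate, K2CO3, MeOH, 0 °C → rt; then LiOH, H2O, rt; aq. HCl to pH 3
Reagents that add atoms: dimethyl (1-diazo-2-oxopropyl)phosphonate CC(=O)C(=[N+]=[N-])P(=O)(OC)OC; lithium hydroxide [Li+].[OH-]
Why: Ohira–Bestmann (Seyferth–Gilbert) homologation converts the aldehyde into the terminal alkyne under mildly basic conditions known to preserve α-stereocentres, and in-flask saponification delivers the acid, which is purified by acid–base extraction without isolating the volatile ester.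

Step 5
Reactants: 11 (3R)-3-ethynylhexanoic acid
Product: 13 triisopropylsilyl (3R)-3-[(triisopropylsilyloxy)ethynyl]hexanoate, via dilithium ynolate carboxylate 12 (not isolated)
Conditions: LiN(SiMe3)2 (2.1 equiv), THF, −78 °C; t-BuOOLi (from t-BuOOH and LiN(SiMe3)2), −78 → 0 °C; iPr3SiOTf (2.2 equiv), −78 → 0 °C
Reagents that add atoms: tert-butyl hydroperoxide CC(C)(C)OO; triisopropylsilyl trifluoromethanesulfonate CC(C)[Si](C(C)C)(C(C)C)OS(=O)(=O)C(F)(F)F
Why: Acetylide oxidation with lithium tert-butyl peroxide gives the ynolate, which the bulky silyl triflate traps on oxygen; the carboxyl is present as its lithium salt, which the amide base cannot enolize (a methyl ester would be), and it emerges as a silyl ester.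

Step 6
Reactants: 5 3-ethoxy-4-(3-methylbut-2-en-1-yl)cyclobut-2-en-1-one; 13 triisopropylsilyl (3R)-3-[(triisopropylsilyloxy)ethynyl]hexanoate
Product: 18 triisopropylsilyl (3R)-3-[4-ethoxy-2-hydroxy-3-(3-methylbut-2-en-1-yl)-6-(triisopropylsilyloxy)phenyl]hexanoate, via vinylketene 14 (not isolated), via vinylcyclobutenone adduct 15 (not isolated), via dienylketene 16 (not isolated), via cyclohexadienone tautomer 17 (not isolated)
Conditions: toluene, 80 °C then 110 °C, sealed tube, argon; slight excess of 5 added in portions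
Reagents that add atoms: none
Why: Heat opens 5 by a 4π-electrocyclic ring opening (prenyl turning outward) to vinylketene 14, which undergoes a regioselective [2+2] cycloaddition with 13 to give 15; a second 4π opening gives dienylketene 16, and ring A closes by a 6π-electrocyclization joining the ketene carbon (C7) to the prenyl-bearing carbon (C6), after which dienone 17 tautomerizes to phenol 18. This is the Danheiser benzannulation of a cyclobutenone with a siloxyalkyne, a known route to resorcinol monosilyl ethers. The [2+2] event forms C7–C8 and C4a–C8a; no stereocentre is created, the racemic C4 of 5 becomes aromatic, and the side-chain centre cannot enolize under the neutral thermal conditions. The selectivity required is the orientation of the [2+2]: the oxygen-polarized alkyne is nucleophilic at the carbon bearing the side chain, so that carbon bonds to the ketene carbonyl carbon and the chain ends between the new C7 hydroxyl and the C8a silyl ether. The ring therefore emerges with O7 free, O8a silylated, O5 ethylated and C4a–H as the only open position, so the later annulation can engage only O8a and C4a.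

Step 7
Reactants: 18 triisopropylsilyl (3R)-3-[4-ethoxy-2-hydroxy-3-(3-methylbut-2-en-1-yl)-6-(triisopropylsilyloxy)phenyl]hexanoate
Product: 19 (3R)-3-[4-ethoxy-2,6-dihydroxy-3-(3-methylbut-2-en-1-yl)phenyl]hexanoic acid
Conditions: n-Bu4NF (3 equiv), THF, 0 °C; cold 0.5 M HCl to pH 3–4; used at once
Reagents that add atoms: none
Why: Fluoride-mediated Si–O cleavage removes the aryl silyl ether and the silyl ester together, and because no enone is present yet the liberated O8a phenoxide has nothing to add to.

Step 8
Reactants: 19 (3R)-3-[4-ethoxy-2,6-dihydroxy-3-(3-methylbut-2-en-1-yl)phenyl]hexanoic acid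
Product: 20 methyl (3R)-3-[4-ethoxy-2,6-dihydroxy-3-(3-methylbut-2-en-1-yl)phenyl]hexanoate
Conditions: Me3SiCHN2 (1.3 equiv), MeOH–toluene (1:3), 0 °C
Reagents that add atoms: (trimethylsilyl)diazomethane C[Si](C)(C)C=[N+]=[N-]
Why: Esterification with (trimethylsilyl)diazomethane in methanol methylates the carboxylic acid far faster than the electron-rich, weakly acidic phenols, so the methyl ester should form chemoselectively.

Step 9
Reactants: 20 methyl (3R)-3-[4-ethoxy-2,6-dihydroxy-3-(3-methylbut-2-en-1-yl)phenyl]hexanoate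
Product: 21 methyl (3R)-3-[4-ethoxy-3-formyl-2,6-dihydroxy-5-(3-methylbut-2-en-1-yl)phenyl]hexanoate
Conditions: MgCl2 (3 equiv), Et3N (6 equiv), (CH2O)n (8 equiv), MeCN, 75 °C; 1 M HCl work-up
Reagents that add atoms: paraformaldehyde (as formaldehyde) C=O
Why: Magnesium-mediated ortho-formylation (Casnati–Skattebøl) is specific for the carbon ortho to a free phenol, and C4a, next to O8a–H, is the only unsubstituted ring carbon; the mildly basic conditions spare the prenyl alkene and the ester.

Step 10
Reactants: 21 methyl (3R)-3-[4-ethoxy-3-formyl-2,6-dihydroxy-5-(3-methylbut-2-en-1-yl)phenyl]hexanoate; 22 but-2-yne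
Product: 23 methyl (3R)-3-{4-ethoxy-2,6-dihydroxy-3-[(2E)-2-methylbut-2-enoyl]-5-(3-methylbut-2-en-1-yl)phenyl}hexanoate
Conditions: [RhCl(C8H12)]2 (2.5 mol%), Fe(C5H4PPh2)2 (5 mol%), Na2CO3 (10 mol%), excess but-2-yne, toluene, 80 °C, sealed tube
Reagents that add atoms: none
Why: In this phenoxide-chelated rhodium-catalysed hydroacylation of an internal alkyne by a salicylaldehyde, the formyl C–H bond adds syn across one molecule of but-2-yne to give the (E)-enone (tigloyl ketone) with nothing released, under near-neutral conditions that avoid the Lewis acids of a Friedel–Crafts acylation, which an ortho-prenylphenol would not tolerate; the trisubstituted prenyl alkene is inert.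

Step 11
Reactants: 23 methyl (3R)-3-{4-ethoxy-2,6-dihydroxy-3-[(2E)-2-methylbut-2-enoyl]-5-(3-methylbut-2-en-1-yl)phenyl}hexanoate
Product: 24 methyl (3R)-3-[(2R,3S)-5-ethoxy-7-hydroxy-2,3-dimethyl-6-(3-methylbut-2-en-1-yl)-4-oxo-3,4-dihydro-2H-chromen-8-yl]hexanoate
Conditions: quinine (0.3 equiv), PhCl, 15 °C, dark
Reagents that add atoms: none
Why: In this cinchona-alkaloid-catalysed intramolecular oxa-Michael addition the quinuclidine activates O8a–H while the alkaloid hydroxyl binds the ketone, so O8a adds to one enone face and sets C2 (R), and kinetic protonation of the enol anti to the new C2 methyl sets C3 (S), i.e. the cis isomer; O5 is blocked as its ethyl ether, so only O8a can close.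

Step 12
Reactants: 24 methyl (3R)-3-[(2R,3S)-5-ethoxy-7-hydroxy-2,3-dimethyl-6-(3-methylbut-2-en-1-yl)-4-oxo-3,4-dihydro-2H-chromen-8-yl]hexanoate
Product: 25 methyl (3R)-3-[(2R,3S)-5,7-dihydroxy-2,3-dimethyl-6-(3-methylbut-2-en-1-yl)-4-oxo-3,4-dihydro-2H-chromen-8-yl]hexanoate
Conditions: BCl3 (3 equiv), CH2Cl2, −78 → −30 °C; ice-water
Reagents that add atoms: none
Why: Chelation-assisted ether cleavage: BCl3 bridges the C4 carbonyl and O5 and chloride removes the ethyl group, a reaction selective for the ether peri to a carbonyl and expected to run cold enough to spare the ester, the prenyl group and the three stereocentres.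

Compound list
1 | 5-methylhex-4-enoic acid | CC(C)=CCCC(=O)O | starting material
2 | ethoxyacetylene | CCOC#C | starting material
3 | 5-methylhex-4-enoyl chloride | CC(C)=CCCC(=O)Cl | intermediate
4 | prenylketene (5-methylhexa-1,4-dien-1-one) | CC(C)=CCC=C=O | intermediate
5 | 3-ethoxy-4-(3-methylbut-2-en-1-yl)cyclobut-2-en-1-one (racemic) | CCOC1=CC(=O)C1CC=C(C)C | intermediate
6 | (4R)-4-propyldihydrofuran-2(3H)-one | CCC[C@H](CC(=O)O1)C1 | starting material
7 | sodium (3R)-3-(hydroxymethyl)hexanoate | CCC[C@H](CC(=O)[O-])CO.[Na+] | intermediate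
8 | methyl (3R)-3-(hydroxymethyl)hexanoate | CCC[C@H](CC(=O)OC)CO | intermediate
9 | methyl (3R)-3-formylhexanoate | CCC[C@H](CC(=O)OC)C=O | intermediate
10 | methyl (3R)-3-ethynylhexanoate | CCC[C@H](CC(=O)OC)C#C | intermediate
11 | (3R)-3-ethynylhexanoic acid | CCC[C@H](CC(=O)O)C#C | intermediate
12 | dilithium (3R)-3-(oxidoethynyl)hexanoate (ynolate carboxylate) | CCC[C@H](CC(=O)[O-])C#C[O-].[Li+].[Li+] | intermediate
13 | triisopropylsilyl (3R)-3-[(triisopropylsilyloxy)ethynyl]hexanoate | CCC[C@H](CC(=O)O[Si](C(C)C)(C(C)C)C(C)C)C#CO[Si](C(C)C)(C(C)C)C(C)C | intermediate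
14 | (3Z)-3-ethoxy-7-methylocta-1,3,6-trien-1-one (vinylketene) | O=C=C/C(OCC)=C/CC=C(C)C | intermediate
15 | triisopropylsilyl (3R)-3-{3-[(1Z)-1-ethoxy-5-methylhexa-1,4-dien-1-yl]-4-oxo-2-(triisopropylsilyloxy)cyclobut-1-en-1-yl}hexanoate (both epimers at the ring sp3 carbon) | CCC[C@H](CC(=O)O[Si](C(C)C)(C(C)C)C(C)C)C1=C(O[Si](C(C)C)(C(C)C)C(C)C)C(C1=O)/C(OCC)=C/CC=C(C)C | intermediate
16 | triisopropylsilyl (3R)-3-[(3E,5Z)-5-ethoxy-9-methyl-1-oxo-3-(triisopropylsilyloxy)deca-1,3,5,8-tetraen-2-yl]hexanoate (dienylketene) | CCC[C@H](CC(=O)O[Si](C(C)C)(C(C)C)C(C)C)C(=C=O)/C(O[Si](C(C)C)(C(C)C)C(C)C)=C\C(OCC)=C\CC=C(C)C | intermediate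
17 | triisopropylsilyl (3R)-3-[4-ethoxy-5-(3-methylbut-2-en-1-yl)-6-oxo-2-(triisopropylsilyloxy)cyclohexa-1,3-dien-1-yl]hexanoate (keto tautomer of 18) | CCC[C@H](CC(=O)O[Si](C(C)C)(C(C)C)C(C)C)C1=C(O[Si](C(C)C)(C(C)C)C(C)C)C=C(OCC)C(CC=C(C)C)C1=O | intermediate
18 | triisopropylsilyl (3R)-3-[4-ethoxy-2-hydroxy-3-(3-methylbut-2-en-1-yl)-6-(triisopropylsilyloxy)phenyl]hexanoate | CCC[C@H](CC(=O)O[Si](C(C)C)(C(C)C)C(C)C)c1c(O)c(CC=C(C)C)c(OCC)cc1O[Si](C(C)C)(C(C)C)C(C)C | intermediate
19 | (3R)-3-[4-ethoxy-2,6-dihydroxy-3-(3-methylbut-2-en-1-yl)phenyl]hexanoic acid | CCC[C@H](CC(=O)O)c1c(O)c(CC=C(C)C)c(OCC)cc1O | intermediate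
20 | methyl (3R)-3-[4-ethoxy-2,6-dihydroxy-3-(3-methylbut-2-en-1-yl)phenyl]hexanoate | CCC[C@H](CC(=O)OC)c1c(O)c(CC=C(C)C)c(OCC)cc1O | intermediate
21 | methyl (3R)-3-[4-ethoxy-3-formyl-2,6-dihydroxy-5-(3-methylbut-2-en-1-yl)phenyl]hexanoate | CCC[C@H](CC(=O)OC)c1c(O)c(CC=C(C)C)c(OCC)c(C=O)c1O | intermediate
22 | but-2-yne | CC#CC | starting material
23 | methyl (3R)-3-{4-ethoxy-2,6-dihydroxy-3-[(2E)-2-methylbut-2-enoyl]-5-(3-methylbut-2-en-1-yl)phenyl}hexanoate | CCC[C@H](CC(=O)OC)c1c(O)c(CC=C(C)C)c(OCC)c(C(=O)/C(C)=C/C)c1O | intermediate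
24 | methyl (3R)-3-[(2R,3S)-5-ethoxy-7-hydroxy-2,3-dimethyl-6-(3-methylbut-2-en-1-yl)-4-oxo-3,4-dihydro-2H-chromen-8-yl]hexanoate | CCC[C@H](CC(=O)OC)c1c(O)c(CC=C(C)C)c(OCC)c2c1O[C@H](C)[C@H](C)C2=O | intermediate
25 | methyl (3R)-3-[(2R,3S)-5,7-dihydroxy-2,3-dimethyl-6-(3-methylbut-2-en-1-yl)-4-oxo-3,4-dihydro-2H-chromen-8-yl]hexanoate | CCC[C@H](CC(=O)OC)c1c(O)c(CC=C(C)C)c(O)c2c1O[C@H](C)[C@H](C)C2=O | target

Total step count: 12 steps.
Longest linear sequence: 11 steps (steps 2–12, from lactone 6).

Steps most likely to fail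

Step 6. The vinylketene may be lost to self-condensation, or to acylation of the phenol being formed, before the α-branched siloxyalkyne captures it. The long heating needed to open the cyclobutenone may also degrade the silyl ynol ether. The fallback sets out from alkyne 13 and comes back at phenol 18. It replaces the electrocyclic opening by a base-induced 1,4-elimination that releases the same vinylketene 14 at low temperature. Ethyl acetoacetate is alkylated at C4 through its dianion (NaH, then n-BuLi, THF, 0 °C; 1-bromo-3-methylbut-2-ene) to give ethyl 7-methyl-3-oxooct-6-enoate F1. Triethyl orthoformate with catalytic p-TsOH in EtOH converts it into the enol ether ethyl (2E)-3-ethoxy-7-methylocta-2,6-dienoate F2. KOH in aqueous EtOH gives (2E)-3-ethoxy-7-methylocta-2,6-dienoic acid F3, and (COCl)2 gives (2E)-3-ethoxy-7-methylocta-2,6-dienoyl chloride F4. Slow addition of F4 to 13 and Et3N in toluene at 25–40 °C should generate 14 by γ-deprotonation and loss of chloride, at low concentration and in the presence of the ketenophile. A short period at 110 °C then carries adduct 15 through 16 and 17 to 18.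

Step 11. The alkaloid may discriminate poorly between the enone faces, since the more acidic C7 phenol can tie up the amine. The kinetic cis product may also drift to the trans isomer through enolization at C3. The fallback sets out from enone 23 and comes back at chromanone 24. It gives up catalyst control and uses the fixed side-chain centre as the handle for separation. Closure with catalytic Et3N in CH2Cl2 at 0 °C, stopped early, should give the kinetic cis-chromanone as two diastereomers, 24 and methyl (3R)-3-[(2S,3R)-5-ethoxy-7-hydroxy-2,3-dimethyl-6-(3-methylbut-2-en-1-yl)-4-oxo-3,4-dihydro-2H-chromen-8-yl]hexanoate F5. These differ in their relation to the (3R) side-chain centre and should separate by preparative HPLC.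

Step 12. Hydrogen chloride released when BCl3 meets the free C7 phenol may add to the prenyl alkene or close it onto O7, and prolonged contact with the Lewis acid may epimerize C3. The fallback sets out from 24 and comes back at target 25. It removes the proton source before the ether cleavage. Et3SiCl and imidazole in DMF give methyl (3R)-3-[(2R,3S)-5-ethoxy-2,3-dimethyl-6-(3-methylbut-2-en-1-yl)-4-oxo-7-(triethylsilyloxy)-3,4-dihydro-2H-chromen-8-yl]hexanoate F6. BCl3 in CH2Cl2 at −78 °C then cleaves the chelated ethyl ether to give methyl (3R)-3-[(2R,3S)-5-hydroxy-2,3-dimethyl-6-(3-methylbut-2-en-1-yl)-4-oxo-7-(triethylsilyloxy)-3,4-dihydro-2H-chromen-8-yl]hexanoate F7. Pyridine-buffered HF·pyridine in THF at 0 °C removes the silyl group under non-basic conditions to give 25.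

Further compounds
F1 | step 6 | ethyl 7-methyl-3-oxooct-6-enoate | CCOC(=O)CC(=O)CCC=C(C)C
F2 | step 6 | ethyl (2E)-3-ethoxy-7-methylocta-2,6-dienoate | CCOC(=O)/C=C(/OCC)CCC=C(C)C
F3 | step 6 | (2E)-3-ethoxy-7-methylocta-2,6-dienoic acid | OC(=O)/C=C(/OCC)CCC=C(C)C
F4 | step 6 | (2E)-3-ethoxy-7-methylocta-2,6-dienoyl chloride | ClC(=O)/C=C(/OCC)CCC=C(C)C
F5 | step 11 | methyl (3R)-3-[(2S,3R)-5-ethoxy-7-hydroxy-2,3-dimethyl-6-(3-methylbut-2-en-1-yl)-4-oxo-3,4-dihydro-2H-chromen-8-yl]hexanoate | CCC[C@H](CC(=O)OC)c1c(O)c(CC=C(C)C)c(OCC)c2c1O[C@@H](C)[C@@H](C)C2=O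
F6 | step 12 | methyl (3R)-3-[(2R,3S)-5-ethoxy-2,3-dimethyl-6-(3-methylbut-2-en-1-yl)-4-oxo-7-(triethylsilyloxy)-3,4-dihydro-2H-chromen-8-yl]hexanoate | CCC[C@H](CC(=O)OC)c1c(O[Si](CC)(CC)CC)c(CC=C(C)C)c(OCC)c2c1O[C@H](C)[C@H](C)C2=O
F7 | step 12 | methyl (3R)-3-[(2R,3S)-5-hydroxy-2,3-dimethyl-6-(3-methylbut-2-en-1-yl)-4-oxo-7-(triethylsilyloxy)-3,4-dihydro-2H-chromen-8-yl]hexanoate | CCC[C@H](CC(=O)OC)c1c(O[Si](CC)(CC)CC)c(CC=C(C)C)c(O)c2c1O[C@H](C)[C@H](C)C2=O
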